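Ring B of the trans-decalin (naphthalene locants: C-1 tigloyloxy, C-2 ketone, C-3 isopropenyl, C-4a angular methyl) is cut at two bonds at once: C-4a–C-4 and C-2–C-3. An iron-hydride hydrogen-atom-transfer radical–polar crossover annulation makes both in one operation: the exocyclic methylene of a monocyclic ring A aldehyde becomes the angular methyl and a tertiary radical, this adds to methyl vinyl ketone, and the resulting enolate closes ring B by aldol addition to the tethered aldehyde. The step exploits the quaternary C-4a next to the C-4 methylene and the C-3 methine α to the oxygenated C-2. Both esters are attached last.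

Key step: step 6

Remark: the decalin locants above are kept for all bicyclic compounds (C-5 secondary methyl, C-6 ring A oxygen, C-8a ring-fusion hydrogen). The C-2 carbinol configuration drawn for 12 and 13 is the one expected from a chair closure; either epimer converges at ketone 14.

Step 1
Reactants: 1 2-methylcyclohex-2-en-1-one
Product: 3 (2S,3R)-3-hydroxy-2-methylcyclohexan-1-one, via β-boryl ketone 2 (not isolated)
Conditions: CuCl (5 mol%), NaOt-Bu, QuinoxP* (whichever enantiomer delivers 3R), B2pin2, MeOH, THF, rt; then NaBO3·4H2O, THF/H2O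
Reagents that add atoms: bis(pinacolato)diboron, CC1(C)OB(OC1(C)C)B1OC(C)(C)C(C)(C)O1 (boron of 2); sodium perborate, O=BO[O-].[Na+] (oxygen of 3)
Why: Copper-catalysed enantioselective conjugate borylation of a cyclic enone should set C-3 under catalyst control, the α-centre should equilibrate to the trans (diequatorial) isomer in the basic medium, and perborate oxidation of the C–B bond proceeds with retention (conjugate borylation–oxidation).

Step 2
Reactants: 3 (2S,3R)-3-hydroxy-2-methylcyclohexan-1-one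
Product: 4 (2S,3R)-3-[(tert-butyldimethylsilyl)oxy]-2-methylcyclohexan-1-one
Conditions: TBSCl, imidazole, DMF, rt
Reagents that add atoms: tert-butyldimethylsilyl chloride, CC(C)(C)[Si](C)(C)Cl
Why: Standard silylation of a secondary alcohol; the mild base should leave the β-oxygenated ketone intact.

Step 3
Reactants: 4 (2S,3R)-3-[(tert-butyldimethylsilyl)oxy]-2-methylcyclohexan-1-one; 5 ethyl bromoacetate
Product: 6 ethyl 2-[(1S,3S,4R)-4-[(tert-butyldimethylsilyl)oxy]-3-methyl-2-oxocyclohexyl]acetate
Conditions: LiN(i-Pr)2, THF, −78 °C; BrCH2CO2Et, DMPU, −78 → −30 °C; then DBU (cat.), CH2Cl2, rt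
Reagents that add atoms: none
Why: Kinetic deprotonation should occur at the unsubstituted α′-methylene (away from the β-silyloxy group), SN2 alkylation installs the acetate arm, and base equilibration of both α-centres should give the all-equatorial 2,6-cis isomer (enolate alkylation under thermodynamic stereocontrol).

Step 4
Reactants: 6 ethyl 2-[(1S,3S,4R)-4-[(tert-butyldimethylsilyl)oxy]-3-methyl-2-oxocyclohexyl]acetate
Product: 7 ethyl 2-[(1S,3R,4R)-4-[(tert-butyldimethylsilyl)oxy]-3-methyl-2-methylidenecyclohexyl]acetate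
Conditions: Zn, CH2Br2, TiCl4, THF/CH2Cl2, 0 °C → rt
Reagents that add atoms: dibromomethane, BrCBr
Why: The non-basic Zn/CH2Br2/TiCl4 methylenation (Lombardo-type) should convert the hindered ketone into the exocyclic alkene without epimerising either α-centre, eliminating the β-silyloxy group or touching the ester.

Step 5
Reactants: 7 ethyl 2-[(1S,3R,4R)-4-[(tert-butyldimethylsilyl)oxy]-3-methyl-2-methylidenecyclohexyl]acetate
Product: 8 2-[(1S,3R,4R)-4-[(tert-butyldimethylsilyl)oxy]-3-methyl-2-methylidenecyclohexyl]acetaldehyde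
Conditions: i-Bu2AlH (1.1 equiv), CH2Cl2, −78 °C; aq. potassium sodium tartrate
Reagents that add atoms: none
Why: Partial ester reduction through the aluminium hemiacetal, which is stable at −78 °C, should stop at the aldehyde; alkene and silyl ether are inert.

Step 6
Reactants: 8 2-[(1S,3R,4R)-4-[(tert-butyldimethylsilyl)oxy]-3-methyl-2-methylidenecyclohexyl]acetaldehyde; 9 but-3-en-2-one (methyl vinyl ketone)
Product: 12 1-[(2R,3R,4aS,5R,6R,8aS)-6-[(tert-butyldimethylsilyl)oxy]-2-hydroxy-4a,5-dimethyldecahydronaphthalen-3-yl]ethan-1-one, via tertiary ring radical 10 (not isolated), via Giese adduct enolate 11 (not isolated)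
Conditions: Fe(acac)3 (30 mol%), PhSiH3, methyl vinyl ketone (3 equiv), EtOH/(CH2OH)2, degassed, 0 °C → rt
Reagents that add atoms: none
Why: An iron hydride generated from Fe(acac)3 and PhSiH3 should transfer a hydrogen atom to the CH2 terminus of the exocyclic alkene, the tertiary radical 10 should add to the β-carbon of methyl vinyl ketone (bond C-4a–C-4), and reduction of the α-keto radical by divalent iron should give enolate 11, whose α-carbon adds to the tethered aldehyde (bond C-3–C-2). The closest known reaction type is the hydrogen-atom-transfer-initiated Giese addition coupled to an intramolecular aldol addition (radical–polar crossover annulation). Ring B is closed in a 6-(enolexo)-exo-trig aldol through a chair transition state. C-4a is under substrate control: the radical is flanked by the equatorial C-5 methyl and the equatorial side arm at C-8a, and the acceptor should add trans to both (the usual anti preference of 2-substituted cyclohexyl radicals), which places the new CH2 equatorial, the methyl axial and makes the ring fusion trans; C-3 should take the acetyl group equatorial in the chair closure, and the C-2 carbinol centre is of no consequence. The step needs hydrogen-atom transfer to the electron-rich 1,1-disubstituted alkene in preference to the enone and bond formation at C-4a on the α-face; the first is secured by the polarity match of a nucleophilic tertiary radical with an electron-poor acceptor in excess, the second by the two flanking substituents, and the aldol is favoured over protonation because it is intramolecular and six-membered.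

Step 7
Reactants: 12 1-[(2R,3R,4aS,5R,6R,8aS)-6-[(tert-butyldimethylsilyl)oxy]-2-hydroxy-4a,5-dimethyldecahydronaphthalen-3-yl]ethan-1-one
Product: 13 (2R,3S,4aS,5R,6R,8aS)-6-[(tert-butyldimethylsilyl)oxy]-4a,5-dimethyl-3-(prop-1-en-2-yl)decahydronaphthalen-2-ol
Conditions: Zn, CH2Br2, TiCl4, THF/CH2Cl2, 0 °C → rt
Reagents that add atoms: dibromomethane, BrCBr
Why: The same non-basic methylenation should turn the methyl ketone into the isopropenyl group while avoiding retro-aldol cleavage of the β-hydroxy ketone and epimerisation at C-3; the free hydroxyl is tolerated.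

Step 8
Reactants: 13 (2R,3S,4aS,5R,6R,8aS)-6-[(tert-butyldimethylsilyl)oxy]-4a,5-dimethyl-3-(prop-1-en-2-yl)decahydronaphthalen-2-ol
Product: 14 (3S,4aS,5R,6R,8aS)-6-[(tert-butyldimethylsilyl)oxy]-4a,5-dimethyl-3-(prop-1-en-2-yl)octahydronaphthalen-2(1H)-one
Conditions: Dess–Martin periodinane, NaHCO3, CH2Cl2, 0 °C → rt
Reagents that add atoms: none
Why: Buffered Dess–Martin oxidation should give the β,γ-unsaturated ketone without moving the alkene into conjugation; the equatorial isopropenyl group at C-3 is the thermodynamically preferred epimer, so a minor C-3 epimer can be equilibrated here.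

Step 9
Reactants: 14 (3S,4aS,5R,6R,8aS)-6-[(tert-butyldimethylsilyl)oxy]-4a,5-dimethyl-3-(prop-1-en-2-yl)octahydronaphthalen-2(1H)-one
Product: 15 (1S,3S,4aR,5R,6R,8aR)-6-[(tert-butyldimethylsilyl)oxy]-1-hydroxy-4a,5-dimethyl-3-(prop-1-en-2-yl)octahydronaphthalen-2(1H)-one
Conditions: KN(SiMe3)2 (1.1 equiv), THF, −78 °C; 2-(phenylsulfonyl)-3-phenyloxaziridine, −78 °C; AcOH quench
Reagents that add atoms: 2-(phenylsulfonyl)-3-phenyloxaziridine, O=S(=O)(c1ccccc1)N1OC1c1ccccc1
Why: Kinetic deprotonation should take place at the C-1 methylene (the C-3 methine is hindered and its C–H bond is held in the plane of the isopropenyl group by allylic strain), and oxygen transfer to the enolate on the face opposite the axial angular methyl should give the equatorial (1S) α-hydroxy ketone (enolate hydroxylation with a Davis oxaziridine).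

Step 10
Reactants: 15 (1S,3S,4aR,5R,6R,8aR)-6-[(tert-butyldimethylsilyl)oxy]-1-hydroxy-4a,5-dimethyl-3-(prop-1-en-2-yl)octahydronaphthalen-2(1H)-one; 16 (2E)-2-methylbut-2-enoyl chloride (tigloyl chloride)
Product: 17 (1S,3S,4aR,5R,6R,8aR)-6-[(tert-butyldimethylsilyl)oxy]-4a,5-dimethyl-2-oxo-3-(prop-1-en-2-yl)decahydronaphthalen-1-yl (2E)-2-methylbut-2-enoate
Conditions: tigloyl chloride, pyridine, DMAP (cat.), CH2Cl2, 0 °C → rt
Reagents that add atoms: none
Why: Acylation of the secondary α-ketol with the acid chloride; the E-configured tiglate is the stable geometric isomer and should not isomerise.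

Step 11
Reactants: 17 (1S,3S,4aR,5R,6R,8aR)-6-[(tert-butyldimethylsilyl)oxy]-4a,5-dimethyl-2-oxo-3-(prop-1-en-2-yl)decahydronaphthalen-1-yl (2E)-2-methylbut-2-enoate
Product: 18 (1S,3S,4aR,5R,6R,8aR)-6-hydroxy-4a,5-dimethyl-2-oxo-3-(prop-1-en-2-yl)decahydronaphthalen-1-yl (2E)-2-methylbut-2-enoate
Conditions: HF·pyridine, pyridine, THF, 0 °C → rt
Reagents that add atoms: none
Why: Buffered fluoride cleavage of the silyl ether should leave the α-acyloxy ketone (no acyl migration or epimerisation under non-basic conditions) and both alkenes untouched.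

Step 12
Reactants: 18 (1S,3S,4aR,5R,6R,8aR)-6-hydroxy-4a,5-dimethyl-2-oxo-3-(prop-1-en-2-yl)decahydronaphthalen-1-yl (2E)-2-methylbut-2-enoate; 19 3-methylbut-2-enoic acid (senecioic acid)
Product: 20 (1S,3S,4aR,5R,6R,8aR)-4a,5-dimethyl-6-[(3-methylbut-2-enoyl)oxy]-2-oxo-3-(prop-1-en-2-yl)decahydronaphthalen-1-yl (2E)-2-methylbut-2-enoate (CNP0164025.1)
Conditions: 3-methylbut-2-enoic acid, EDC·HCl, DMAP, CH2Cl2, rt
Reagents that add atoms: none
Why: Carbodiimide (Steglich-type) esterification of the equatorial secondary alcohol; using the free acid instead of the acid chloride with amine base should avoid deconjugation of the senecioate.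

Compound list
1 | 2-methylcyclohex-2-en-1-one | CC1=CCCCC1=O | starting material
2 | (2S,3R)-2-methyl-3-(4,4,5,5-tetramethyl-1,3,2-dioxaborolan-2-yl)cyclohexan-1-one | O=C1[C@@H](C)[C@H](B2OC(C)(C)C(C)(C)O2)CCC1 | intermediate (not isolated)
3 | (2S,3R)-3-hydroxy-2-methylcyclohexan-1-one | O=C1[C@@H](C)[C@H](O)CCC1 | intermediate
4 | (2S,3R)-3-[(tert-butyldimethylsilyl)oxy]-2-methylcyclohexan-1-one | O=C1[C@@H](C)[C@H](O[Si](C)(C)C(C)(C)C)CCC1 | intermediate
5 | ethyl bromoacetate | CCOC(=O)CBr | starting material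
6 | ethyl 2-[(1S,3S,4R)-4-[(tert-butyldimethylsilyl)oxy]-3-methyl-2-oxocyclohexyl]acetate | O=C1[C@@H](C)[C@H](O[Si](C)(C)C(C)(C)C)CC[C@H]1CC(=O)OCC | intermediate
7 | ethyl 2-[(1S,3R,4R)-4-[(tert-butyldimethylsilyl)oxy]-3-methyl-2-methylidenecyclohexyl]acetate | C=C1[C@@H](C)[C@H](O[Si](C)(C)C(C)(C)C)CC[C@H]1CC(=O)OCC | intermediate
8 | 2-[(1S,3R,4R)-4-[(tert-butyldimethylsilyl)oxy]-3-methyl-2-methylidenecyclohexyl]acetaldehyde | C=C1[C@@H](C)[C@H](O[Si](C)(C)C(C)(C)C)CC[C@H]1CC=O | intermediate
9 | but-3-en-2-one (methyl vinyl ketone) | CC(=O)C=C | starting material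
10 | tertiary ring radical from 8 (radical centre at the future C-4a, other centres as in 8) | C[C]1[C@@H](C)[C@H](O[Si](C)(C)C(C)(C)C)CC[C@H]1CC=O | intermediate (not isolated)
11 | enolate of the Giese adduct (iron enolate, drawn as the anion; enolate geometry not defined) | CC([O-])=CC[C@]1(C)[C@@H](C)[C@H](O[Si](C)(C)C(C)(C)C)CC[C@H]1CC=O | intermediate (not isolated)
12 | 1-[(2R,3R,4aS,5R,6R,8aS)-6-[(tert-butyldimethylsilyl)oxy]-2-hydroxy-4a,5-dimethyldecahydronaphthalen-3-yl]ethan-1-one | CC(=O)[C@@H]1C[C@]2(C)[C@@H](C)[C@H](O[Si](C)(C)C(C)(C)C)CC[C@H]2C[C@H]1O | intermediate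
13 | (2R,3S,4aS,5R,6R,8aS)-6-[(tert-butyldimethylsilyl)oxy]-4a,5-dimethyl-3-(prop-1-en-2-yl)decahydronaphthalen-2-ol | C=C(C)[C@@H]1C[C@]2(C)[C@@H](C)[C@H](O[Si](C)(C)C(C)(C)C)CC[C@H]2C[C@H]1O | intermediate
14 | (3S,4aS,5R,6R,8aS)-6-[(tert-butyldimethylsilyl)oxy]-4a,5-dimethyl-3-(prop-1-en-2-yl)octahydronaphthalen-2(1H)-one | C=C(C)[C@@H]1C[C@]2(C)[C@@H](C)[C@H](O[Si](C)(C)C(C)(C)C)CC[C@H]2CC1=O | intermediate
15 | (1S,3S,4aR,5R,6R,8aR)-6-[(tert-butyldimethylsilyl)oxy]-1-hydroxy-4a,5-dimethyl-3-(prop-1-en-2-yl)octahydronaphthalen-2(1H)-one | C=C(C)[C@@H]1C[C@]2(C)[C@@H](C)[C@H](O[Si](C)(C)C(C)(C)C)CC[C@H]2[C@H](O)C1=O | intermediate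
16 | (2E)-2-methylbut-2-enoyl chloride (tigloyl chloride) | ClC(=O)/C(C)=C/C | starting material
17 | (1S,3S,4aR,5R,6R,8aR)-6-[(tert-butyldimethylsilyl)oxy]-4a,5-dimethyl-2-oxo-3-(prop-1-en-2-yl)decahydronaphthalen-1-yl (2E)-2-methylbut-2-enoate | C=C(C)[C@@H]1C[C@]2(C)[C@@H](C)[C@H](O[Si](C)(C)C(C)(C)C)CC[C@H]2[C@H](OC(=O)/C(C)=C/C)C1=O | intermediate
18 | (1S,3S,4aR,5R,6R,8aR)-6-hydroxy-4a,5-dimethyl-2-oxo-3-(prop-1-en-2-yl)decahydronaphthalen-1-yl (2E)-2-methylbut-2-enoate | C=C(C)[C@@H]1C[C@]2(C)[C@@H](C)[C@H](O)CC[C@H]2[C@H](OC(=O)/C(C)=C/C)C1=O | intermediate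
19 | 3-methylbut-2-enoic acid (senecioic acid) | CC(C)=CC(=O)O | starting material
20 | (1S,3S,4aR,5R,6R,8aR)-4a,5-dimethyl-6-[(3-methylbut-2-enoyl)oxy]-2-oxo-3-(prop-1-en-2-yl)decahydronaphthalen-1-yl (2E)-2-methylbut-2-enoate | C=C(C)[C@@H]1C[C@]2(C)[C@@H](C)[C@H](OC(=O)C=C(C)C)CC[C@H]2[C@H](OC(=O)/C(C)=C/C)C1=O | target

Total step count: 12. Longest linear sequence: 12 steps (from 1).

Steps most likely to fail

Step 6. What may go wrong: insufficient facial control in the intermolecular radical addition at C-4a (addition on the axial face would lead into the cis-fused series), or protonation of the enolate before ring closure. The fallback sets out from 8 and returns at 12. Morita–Baylis–Hillman reaction of aldehyde 8 with methyl vinyl ketone (DABCO) should give 4-hydroxy-5-[(1S,3R,4R)-4-[(tert-butyldimethylsilyl)oxy]-3-methyl-2-methylidenecyclohexyl]-3-methylidenepentan-2-one F1, in which the C-2–C-3 bond already exists. Exposure of F1 to Fe(acac)3 and PhSiH3 in EtOH should generate the same tertiary radical. It now closes ring B intramolecularly by 6-endo addition to the enone CH2, through a chair transition state with the tether equatorial, so the ring fusion is set by the ring closure. Reduction and protonation of the α-keto radical give 12 as carbinol epimers that converge at 14.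

Step 9. What may go wrong: loss of regiocontrol in the enolisation, that is competing removal of the doubly activated C-3 methine, which would lead to oxygenation at C-3 or migration of the alkene into conjugation. The fallback sets out from 8 and returns at 15; it brings the C-1 oxygen in before ring B exists. Amine-catalysed α-benzoyloxylation of aldehyde 8 (dibenzoyl peroxide, catalytic (S)-2-tritylpyrrolidine, THF) should give (1S)-1-[(1R,3R,4R)-4-[(tert-butyldimethylsilyl)oxy]-3-methyl-2-methylidenecyclohexyl]-2-oxoethyl benzoate F2. The annulation of step 6 should then give (1S,2S,3R,4aR,5R,6R,8aR)-3-acetyl-6-[(tert-butyldimethylsilyl)oxy]-2-hydroxy-4a,5-dimethyldecahydronaphthalen-1-yl benzoate F3. Methylenation as in step 7 should give (1S,2S,3S,4aR,5R,6R,8aR)-6-[(tert-butyldimethylsilyl)oxy]-2-hydroxy-4a,5-dimethyl-3-(prop-1-en-2-yl)decahydronaphthalen-1-yl benzoate F4. Dess–Martin oxidation should give (1S,3S,4aR,5R,6R,8aR)-6-[(tert-butyldimethylsilyl)oxy]-4a,5-dimethyl-2-oxo-3-(prop-1-en-2-yl)decahydronaphthalen-1-yl benzoate F5. K2CO3 in MeOH then removes the benzoate, with C-1 free to settle in the equatorial configuration, and gives 15.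

Step 1. What may go wrong: insufficient enantioselectivity or conversion in the conjugate borylation of the α-substituted enone. The fallback sets out from 1 and returns at 4. Corey–Bakshi–Shibata reduction of 1 (oxazaborolidine catalyst, BH3·SMe2) should give (1R)-2-methylcyclohex-2-en-1-ol F6. Silylation (TBSCl, imidazole) gives tert-butyldimethyl{[(1R)-2-methylcyclohex-2-en-1-yl]oxy}silane F7. Hydroboration–oxidation (BH3·THF; H2O2, NaOH) anti to the silyloxy group should give (1R,2S,3R)-3-[(tert-butyldimethylsilyl)oxy]-2-methylcyclohexan-1-ol F8. Dess–Martin oxidation gives the cis ketone (2R,3R)-3-[(tert-butyldimethylsilyl)oxy]-2-methylcyclohexan-1-one F9, and epimerisation of its α-centre (DBU, CH2Cl2) gives the trans ketone 4.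

Further compounds
F1 | step 6 | 4-hydroxy-5-[(1S,3R,4R)-4-[(tert-butyldimethylsilyl)oxy]-3-methyl-2-methylidenecyclohexyl]-3-methylidenepentan-2-one | C=C1[C@@H](C)[C@H](O[Si](C)(C)C(C)(C)C)CC[C@H]1CC(O)C(=C)C(C)=O
F2 | step 9 | (1S)-1-[(1R,3R,4R)-4-[(tert-butyldimethylsilyl)oxy]-3-methyl-2-methylidenecyclohexyl]-2-oxoethyl benzoate | C=C1[C@@H](C)[C@H](O[Si](C)(C)C(C)(C)C)CC[C@H]1[C@H](OC(=O)c1ccccc1)C=O
F3 | step 9 | (1S,2S,3R,4aR,5R,6R,8aR)-3-acetyl-6-[(tert-butyldimethylsilyl)oxy]-2-hydroxy-4a,5-dimethyldecahydronaphthalen-1-yl benzoate | CC(=O)[C@@H]1C[C@]2(C)[C@@H](C)[C@H](O[Si](C)(C)C(C)(C)C)CC[C@H]2[C@H](OC(=O)c2ccccc2)[C@H]1O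
F4 | step 9 | (1S,2S,3S,4aR,5R,6R,8aR)-6-[(tert-butyldimethylsilyl)oxy]-2-hydroxy-4a,5-dimethyl-3-(prop-1-en-2-yl)decahydronaphthalen-1-yl benzoate | C=C(C)[C@@H]1C[C@]2(C)[C@@H](C)[C@H](O[Si](C)(C)C(C)(C)C)CC[C@H]2[C@H](OC(=O)c2ccccc2)[C@H]1O
F5 | step 9 | (1S,3S,4aR,5R,6R,8aR)-6-[(tert-butyldimethylsilyl)oxy]-4a,5-dimethyl-2-oxo-3-(prop-1-en-2-yl)decahydronaphthalen-1-yl benzoate | C=C(C)[C@@H]1C[C@]2(C)[C@@H](C)[C@H](O[Si](C)(C)C(C)(C)C)CC[C@H]2[C@H](OC(=O)c2ccccc2)C1=O
F6 | step 1 | (1R)-2-methylcyclohex-2-en-1-ol | CC1=CCCC[C@H]1O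
F7 | step 1 | tert-butyldimethyl{[(1R)-2-methylcyclohex-2-en-1-yl]oxy}silane | CC1=CCCC[C@H]1O[Si](C)(C)C(C)(C)C
F8 | step 1 | (1R,2S,3R)-3-[(tert-butyldimethylsilyl)oxy]-2-methylcyclohexan-1-ol | O[C@H]1[C@H](C)[C@H](O[Si](C)(C)C(C)(C)C)CCC1
F9 | step 1 | (2R,3R)-3-[(tert-butyldimethylsilyl)oxy]-2-methylcyclohexan-1-one | O=C1[C@H](C)[C@H](O[Si](C)(C)C(C)(C)C)CCC1
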